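Remark on the chemistry: the target is the methyl ester of the tridepside gyrophoric acid and has no stereocentre, so no configuration has to be set. Ring atoms are numbered as in orsellinic acid (C-1 bears the carbonyl carbon, O-2 and O-4 are the phenolic oxygens, C-6 bears the methyl group). Compounds 1 and 4 are taken as commercial. The acylketene 5 is a transient that 3 releases afresh whenever it is heated, so steps 3 and 4 pass through the same species and it is never stored.

## The problem

The target 11 is a linear chain of three 2,4-dihydroxy-6-methylbenzoyl (orsellinoyl) rings: ring A carries the methyl ester, ring B is in the middle, and ring C ends in a free resorcinol. The rings are joined by two aryl ester bonds, each running from the carbonyl carbon on C-1 of one ring to O-4 of the next. Each of these carbonyl carbons sits between an ortho hydroxyl and an ortho methyl group, so the corresponding benzoic acids are hindered, acylate slowly when activated, and decarboxylate easily as free ortho-hydroxy acids. Of the five phenolic oxygens only O-4 of ring A and O-4 of ring B may be acylated, and an acyl donor that already carries a free O-4 would condense with itself, which is why the usual answer is to protect every phenol. The aryl ester bonds are cleaved or scrambled by alkoxide, hydroxide and amine nucleophiles, so once the first depside bond exists the chemistry must avoid nucleophilic base. There is no stereocentre; the whole difficulty is site selectivity among phenols and formation of two hindered, labile ester bonds. The feature that makes the key step possible is that in rings B and C the ester carbonyl carbon, C-1, C-2 (with its oxygen), C-3, C-4 (with its oxygen), C-5, C-6 and the 6-methyl carbon form one unbranched eight-carbon chain with oxygen on every second carbon, closed into the ring by the single bond C-1–C-6, so that each of these rings is a folded 3,5,7-trioxooctanoyl chain. The ester bond can therefore be made first, from a ketene carbon, and the ring closed afterwards by an aldol condensation.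

## Retrosynthesis

Target 11 to didepside 8 and diketo-dioxinone 3. Ring C is taken apart completely. Rehydration at C-6 and cleavage of the ring bond C-1–C-6 (aldol retron) lead through aldol adduct 10 to the open aryl 3,5,7-trioxooctanoate 9. Cleavage of the bond between the ester carbonyl carbon and O-4 of ring B then gives methyl lecanorate 8 and acylketene 5, whose stable form is 6-(2,4-dioxopentyl)-2,2-dimethyl-4H-1,3-dioxin-4-one 3. The neighbouring cut, the ester bond alone, would leave a hindered benzoic acid with two phenols to protect. The present cut removes a whole ring and every protecting group, and the acylating carbon becomes an unhindered ketene. The forward reaction must do three things: capture the ketene at O-4 of ring B and not at the two chelated O-2 phenols, close the chain from its C-2 to its C-7, and do so faster than the aryloxide is lost.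

Didepside 8 to methyl orsellinate 4 and 3. The same two bonds are cut in ring B, through aldol adduct 7, aryl triketo ester 6 and acylketene 5. This leads back to 4 (methyl 2,4-dihydroxy-6-methylbenzoate) and a second molecule of 3. The repeat is what makes the plan economical: one building block and one operation serve both depside bonds and both new rings. O-4 of each new ring is set free only by the aromatization, after the ketene is gone, so the chain grows by exactly one ring per cycle. The forward reaction needs selectivity for the unchelated O-4 of 4 over O-2.

Diketo-dioxinone 3 to keto-dioxinone 2. The bond between the terminal acetyl carbon and the adjacent methylene carbon of the side chain is cut (Claisen retron). This gives 2,2-dimethyl-6-(2-oxopropyl)-4H-1,3-dioxin-4-one 2 and an acetyl donor. Cutting here and not at the inner methylene keeps the nucleophile a simple 1,3-dianion that reacts at its terminal carbon. The forward reaction must acylate once, on carbon, and must not let the product cyclize on work-up.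

Keto-dioxinone 2 to dioxinone 1. The bond between the ketone carbon and the methylene carbon on C-6 of the dioxinone is cut, giving commercial 2,2,6-trimethyl-4H-1,3-dioxin-4-one 1 and a second acetyl donor. The dioxinone ring is kept through both acylations because it is a masked acylketene that survives enolate chemistry and opens on heating without any reagent.

## Roads not taken

Alternative 1: the most obvious plan cuts only the two aryl ester C(=O)–O bonds and joins preformed rings. The forward key step is acylation of O-4 of 4, and then of O-4 of ring B of 8, by a fully protected orsellinoyl donor such as 2,4-bis(benzyloxy)-6-methylbenzoyl chloride A1, each time followed by hydrogenolysis. The acyl carbon of A1 is flanked by two ortho substituents and reacts slowly. A1 itself needs perbenzylation, saponification of a hindered ester and chlorination, and every cycle costs a coupling and a deprotection, about seven steps in all against four. The chosen plan never activates a hindered arenecarboxylic acid and needs no protecting group, because the phenols of the incoming ring do not exist when the ester bond is made.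

Alternative 2: the ring is built first from the same open chain and the ester bond made second. Amine-mediated aldol aromatization of 3 would give 7-hydroxy-2,2,5-trimethyl-4H-1,3-benzodioxin-4-one A2, which must be benzylated to 7-(benzyloxy)-2,2,5-trimethyl-4H-1,3-benzodioxin-4-one A3 because its free O-7 would otherwise capture its own acyl group. The forward key step is irradiation of A3 to the quinoketene 3-(benzyloxy)-5-methyl-6-(oxomethylidene)cyclohexa-2,4-dien-1-one A4 and its capture by O-4 of 4. The ketene carbon of A4 is flanked by the methyl group, and each cycle needs aromatization, protection, acyl transfer and hydrogenolysis. The chosen plan uses the same aldol but after the ester bond, which removes the protection and deprotection and halves the step count.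

Alternative 3: the bond between ring carbon C-1 and the carbonyl carbon is cut instead. The forward key step is a carbonylative coupling of 1,5-bis(benzyloxy)-2-iodo-3-methylbenzene A5 with carbon monoxide and the phenol 4 under Pd(OAc)2 and a phosphine. Oxidative addition of zerovalent palladium to an electron-rich carbon–iodine bond between two ortho substituents is slow, and so is the attack of a weakly nucleophilic phenol on the hindered acylpalladium species. The benzyl ethers and their hydrogenolysis remain, and A5 must itself be made by regioselective iodination and benzylation. The plan gains nothing in protecting-group economy and adds a difficult metal-catalysed step to each cycle.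

Key step: step 3

## Route

Step 1
Reactants: 1 2,2,6-trimethyl-4H-1,3-dioxin-4-one
Product: 2 2,2-dimethyl-6-(2-oxopropyl)-4H-1,3-dioxin-4-one
Conditions: LiN(SiMe3)2 (2 equiv), THF, −78 °C; then AcCl (1 equiv), −78 °C; 1 M HCl
Reagents that add atoms: acetyl chloride, CC(Cl)=O
Why: Kinetic deprotonation of the vinylogous ester at the C-6 methyl group, then C-acylation at that carbon (Claisen-type acylation of a dioxinone), should give 2; the second equivalent of base takes up the more acidic product so that it does not quench unreacted nucleophile.

Step 2
Reactants: 2 2,2-dimethyl-6-(2-oxopropyl)-4H-1,3-dioxin-4-one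
Product: 3 6-(2,4-dioxopentyl)-2,2-dimethyl-4H-1,3-dioxin-4-one
Conditions: LiN(iPr)2 (2.3 equiv), THF, −78 °C; then MeC(O)N(OMe)Me, −78 → −20 °C; cold 1 M HCl
Reagents that add atoms: N-methoxy-N-methylacetamide, CC(=O)N(C)OC
Why: Double deprotonation of 2 (first at the methylene between ring and ketone, then at the terminal methyl group) and acylation at the terminal, more nucleophilic carbon is a dianion Claisen acylation; the N-methoxy-N-methylamide stops at the ketone oxidation level until the acid quench, so 3 should form without over-addition.

Step 3
Reactants: 3 6-(2,4-dioxopentyl)-2,2-dimethyl-4H-1,3-dioxin-4-one; 4 methyl orsellinate (methyl 2,4-dihydroxy-6-methylbenzoate)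
Product: 8 methyl lecanorate (methyl 4-[(2,4-dihydroxy-6-methylbenzoyl)oxy]-2-hydroxy-6-methylbenzoate), via acylketene 5 (not isolated), via aryl triketo ester 6 (not isolated), via cyclic aldol adduct 7 (not isolated)
Conditions: 4 (2 equiv), PhMe, 110 °C, slow addition of 3; cool, then Et3N, CH2Cl2, 0 → 23 °C; 1 M HCl work-up
Reagents that add atoms: none
Why: Proposed new method: at 110 °C 3 should lose acetone by retro-[4+2] fragmentation to give acylketene 5, which adds the unchelated O-4 phenol of 4 across its ketene and acyl groups to give aryl triketo ester 6; Et3N then enolizes C-2 of the chain (between the aryl ester and the C-3 ketone), which attacks the C-7 methyl ketone to give 7, and loss of water, completed by the acid work-up, aromatizes the new ring to 8. The closest known reaction type is the thermolysis of diketo-dioxinones in the presence of aliphatic alcohols followed by base-mediated aldol aromatization to alkyl resorcylates, together with the capture of simple acylketenes by phenols; the sequence has not been carried through an aryl 3,5,7-trioxoalkanoate. The ring closes in the 6-(enolendo)-exo-trig mode from chain C-2 to chain C-7, the only six-membered aldol open to a doubly activated carbon, whereas the other six-membered aldol closure, from the terminal methyl group to C-3, would need the least acidic carbon of the chain. The two stereocentres of 7 arise without control and are both erased by the dehydration, so none has to be set. The step needs site selectivity between the two phenols of 4, and this is secured by the hydrogen bond that ties O-2 to the ester carbonyl and by the crowding of O-2 by that ester group. Growth by more than one unit is excluded because O-4 of the new ring does not exist until 5 has been consumed. The competing processes are loss of the aryloxide from 6 by E1cB return to 5, by lactonization through the enol oxygen at C-5 or by Claisen closure from C-6 onto the ester carbonyl; the return to 5 is harmless while 4 is in excess, and the higher acidity of C-2 in an aryl ester speeds the aldol step. An aprotic solvent, a tertiary amine in place of an alkoxide and a low temperature are chosen to hold back the lactonization and the Claisen closure.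

Step 4
Reactants: 8 methyl lecanorate (methyl 4-[(2,4-dihydroxy-6-methylbenzoyl)oxy]-2-hydroxy-6-methylbenzoate); 3 6-(2,4-dioxopentyl)-2,2-dimethyl-4H-1,3-dioxin-4-one
Product: 11 methyl 4-({4-[(2,4-dihydroxy-6-methylbenzoyl)oxy]-2-hydroxy-6-methylbenzoyl}oxy)-2-hydroxy-6-methylbenzoate (CNP0212402.0), via aryl triketo ester 9 (not isolated), via cyclic aldol adduct 10 (not isolated)
Conditions: 3 (1.5 equiv, slow addition), PhMe–1,4-dioxane, 105 °C; cool, then Et3N, CH2Cl2, 0 → 23 °C; 1 M HCl work-up
Reagents that add atoms: none
Why: Proposed new method: the sequence of step 3 is repeated on the next phenol: on heating, 3 again loses acetone to the transient acylketene 5 of step 3, which should be captured by O-4 of ring B, the only one of the three phenols of 8 that is not hydrogen-bonded to an ortho ester carbonyl, and the chain of 9 should close from C-2 to C-7 (6-(enolendo)-exo-trig aldol) to 10 and dehydrate to ring C. The closest known reaction type is again alcohol capture of the acylketene from a diketo-dioxinone followed by base-mediated aldol aromatization of an alkyl 3,5,7-trioxoalkanoate; an aryl ester has not been carried through it, and a tertiary amine in an aprotic solvent is used so that the depside bonds meet no alkoxide. The free O-4 of ring C appears only after the ketene is gone, so the chain cannot grow beyond three rings.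

## Compound list

1 | 2,2,6-trimethyl-4H-1,3-dioxin-4-one | CC1=CC(=O)OC(C)(C)O1 | starting material
2 | 2,2-dimethyl-6-(2-oxopropyl)-4H-1,3-dioxin-4-one | CC(=O)CC1=CC(=O)OC(C)(C)O1 | intermediate
3 | 6-(2,4-dioxopentyl)-2,2-dimethyl-4H-1,3-dioxin-4-one | CC(=O)CC(=O)CC1=CC(=O)OC(C)(C)O1 | intermediate
4 | methyl orsellinate (methyl 2,4-dihydroxy-6-methylbenzoate) | COC(=O)c1c(C)cc(O)cc1O | starting material
5 | acylketene oct-1-ene-1,3,5,7-tetrone (transient, not isolated) | CC(=O)CC(=O)CC(=O)C=C=O | intermediate
6 | methyl 2-hydroxy-6-methyl-4-[(3,5,7-trioxooctanoyl)oxy]benzoate (aryl triketo ester, not isolated) | COC(=O)c1c(C)cc(OC(=O)CC(=O)CC(=O)CC(C)=O)cc1O | intermediate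
7 | methyl 2-hydroxy-4-[(2-hydroxy-2-methyl-4,6-dioxocyclohexane-1-carbonyl)oxy]-6-methylbenzoate (cyclic aldol adduct, mixture of stereoisomers and enol tautomers, not isolated) | COC(=O)c1c(C)cc(OC(=O)C2C(=O)CC(=O)CC2(C)O)cc1O | intermediate
8 | methyl lecanorate (methyl 4-[(2,4-dihydroxy-6-methylbenzoyl)oxy]-2-hydroxy-6-methylbenzoate) | COC(=O)c1c(C)cc(OC(=O)c2c(C)cc(O)cc2O)cc1O | intermediate
9 | methyl 2-hydroxy-4-({2-hydroxy-6-methyl-4-[(3,5,7-trioxooctanoyl)oxy]benzoyl}oxy)-6-methylbenzoate (aryl triketo ester, not isolated) | COC(=O)c1c(C)cc(OC(=O)c2c(C)cc(OC(=O)CC(=O)CC(=O)CC(C)=O)cc2O)cc1O | intermediate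
10 | methyl 2-hydroxy-4-({2-hydroxy-4-[(2-hydroxy-2-methyl-4,6-dioxocyclohexane-1-carbonyl)oxy]-6-methylbenzoyl}oxy)-6-methylbenzoate (cyclic aldol adduct, mixture of stereoisomers and enol tautomers, not isolated) | COC(=O)c1c(C)cc(OC(=O)c2c(C)cc(OC(=O)C3C(=O)CC(=O)CC3(C)O)cc2O)cc1O | intermediate
11 | methyl 4-({4-[(2,4-dihydroxy-6-methylbenzoyl)oxy]-2-hydroxy-6-methylbenzoyl}oxy)-2-hydroxy-6-methylbenzoate (CNP0212402.0) | COC(=O)c1c(C)cc(OC(=O)c2c(C)cc(OC(=O)c3c(C)cc(O)cc3O)cc2O)cc1O | target

## Step count and risks

Total step count: 4. Longest linear sequence: 4 steps (1 → 2 → 3 → 8 → 11); compound 3 is used in both step 3 and step 4.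

Step 3 (key step, proposed new method). The most likely failure is loss of the aryloxide from 6 before the aldol closure. This can happen by E1cB reversion to 5 followed by irreversible intramolecular capture of the ketene by the enol oxygen at C-5, by direct lactonization, or by Claisen closure from C-6 of the chain onto the ester carbonyl. The cause is that the O-4 aryloxide of 4 is a much better leaving group than the alkoxides for which the sequence is established. A smaller risk is ketene capture at the chelated O-2. The fallback uses known chemistry, sets out from 4 and returns at 8. Both phenols of 4 are benzylated (BnBr, K2CO3, DMF, 60 °C) to give methyl 2,4-bis(benzyloxy)-6-methylbenzoate F1. The hindered ester is saponified (KOH, DMSO–H2O, 90 °C) to 2,4-bis(benzyloxy)-6-methylbenzoic acid F2. F2 is activated in situ with trifluoroacetic anhydride (PhMe, 23 °C) in the presence of a second portion of 4, which is acylated only at its unchelated O-4, to give methyl 4-{[2,4-bis(benzyloxy)-6-methylbenzoyl]oxy}-2-hydroxy-6-methylbenzoate F3. Hydrogenolysis (H2, Pd/C, EtOAc) removes both benzyl groups and should give 8.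

Step 4 (proposed new method). Beyond the aryloxide loss described for step 3, three further processes threaten this step: poorer site selectivity now that three phenols compete, low solubility of 8 at the thermolysis stage, and transesterification of the existing depside bond by phenoxide during the amine stage. The fallback uses known chemistry, sets out from 8 and returns at 11. The acid 2,4-bis(benzyloxy)-6-methylbenzoic acid F2, made from 4 as described for step 3, is activated with trifluoroacetic anhydride (PhMe, 23 °C) and acylates the unchelated O-4 of ring B of 8. This gives methyl 4-[(4-{[2,4-bis(benzyloxy)-6-methylbenzoyl]oxy}-2-hydroxy-6-methylbenzoyl)oxy]-2-hydroxy-6-methylbenzoate F4, and hydrogenolysis (H2, Pd/C, EtOAc) should give 11.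

Step 2. The likely failures are proton transfer from the more acidic product to the dianion, O-acylation, and premature aldol aromatization of 3 to a benzodioxinone on basic work-up or on silica. The triketone is prone to the same ring closure that the route uses later. The fallback sets out from 1 and returns at 3, and brings in the four-carbon unit in one piece with its far ketone masked. Compound 1 is deprotonated with LiN(SiMe3)2 (THF, −78 °C) and acylated with (E)-3-methoxybut-2-enoyl chloride to give 6-[(3E)-4-methoxy-2-oxopent-3-en-1-yl]-2,2-dimethyl-4H-1,3-dioxin-4-one F5. Mild aqueous acid (1 M HCl, THF, 0 °C) hydrolyses the enol ether to the 1,3-diketone 3.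

Step 1. The likely failures are consumption of the deprotonated dioxinone by proton transfer from the product, O-acylation, and double acylation. The fallback sets out from 1 and returns at 2, and replaces the acylation by an addition–oxidation sequence. Compound 1 is deprotonated with LiN(SiMe3)2 (THF, −78 °C) and added to acetaldehyde in a vinylogous aldol reaction to give racemic 6-(2-hydroxypropyl)-2,2-dimethyl-4H-1,3-dioxin-4-one F6. Oxidation with Dess–Martin periodinane (CH2Cl2, 23 °C) should give 2.

## Further compounds

F1 | step 3 | methyl 2,4-bis(benzyloxy)-6-methylbenzoate | COC(=O)c1c(C)cc(OCc2ccccc2)cc1OCc1ccccc1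
F2 | step 3 | 2,4-bis(benzyloxy)-6-methylbenzoic acid | Cc1cc(OCc2ccccc2)cc(OCc2ccccc2)c1C(=O)O
F3 | step 3 | methyl 4-{[2,4-bis(benzyloxy)-6-methylbenzoyl]oxy}-2-hydroxy-6-methylbenzoate | COC(=O)c1c(C)cc(OC(=O)c2c(C)cc(OCc3ccccc3)cc2OCc2ccccc2)cc1O
F4 | step 4 | methyl 4-[(4-{[2,4-bis(benzyloxy)-6-methylbenzoyl]oxy}-2-hydroxy-6-methylbenzoyl)oxy]-2-hydroxy-6-methylbenzoate | COC(=O)c1c(C)cc(OC(=O)c2c(C)cc(OC(=O)c3c(C)cc(OCc4ccccc4)cc3OCc3ccccc3)cc2O)cc1O
F5 | step 2 | 6-[(3E)-4-methoxy-2-oxopent-3-en-1-yl]-2,2-dimethyl-4H-1,3-dioxin-4-one | CO/C(C)=C/C(=O)CC1=CC(=O)OC(C)(C)O1
F6 | step 1 | 6-(2-hydroxypropyl)-2,2-dimethyl-4H-1,3-dioxin-4-one (racemic) | CC(O)CC1=CC(=O)OC(C)(C)O1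
A1 | alternative 1 | 2,4-bis(benzyloxy)-6-methylbenzoyl chloride | Cc1cc(OCc2ccccc2)cc(OCc2ccccc2)c1C(Cl)=O
A2 | alternative 2 | 7-hydroxy-2,2,5-trimethyl-4H-1,3-benzodioxin-4-one | Cc1cc(O)cc2OC(C)(C)OC(=O)c12
A3 | alternative 2 | 7-(benzyloxy)-2,2,5-trimethyl-4H-1,3-benzodioxin-4-one | Cc1cc(OCc3ccccc3)cc2OC(C)(C)OC(=O)c12
A4 | alternative 2 | 3-(benzyloxy)-5-methyl-6-(oxomethylidene)cyclohexa-2,4-dien-1-one (quinoketene) | O=C=C1C(C)=CC(OCc2ccccc2)=CC1=O
A5 | alternative 3 | 1,5-bis(benzyloxy)-2-iodo-3-methylbenzene | Cc1cc(OCc2ccccc2)cc(OCc2ccccc2)c1I
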